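The numbers in the tables were computed for substances that don't exist, and the scatter is random.

In this closed, stirred vessel the left-handed and right-handed substrates compete for one single-handed coupling partner, and two flasks have to be judged by the excess of left-handed product at their end.

in all of them: left-handed substrate 17 mM; right-handed substrate 17 mM; precatalyst 0.34 mM
- violet: coupling partner 45 mM; run made earlier
- teal: coupling partner 72 mM; run made earlier
- amber: coupling partner 100 mM; run made earlier
- Wednesday's: coupling partner 42.5 mM; time 10 min
- Monday's: coupling partner 120 mM; time 10 min

| run | time / min | left-handed product / % | right-handed product / % |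
|---|---|---|---|
| violet | 0.417 | 4 | 0 |
| violet | 1.33 | 11 | 8 |
| violet | 2.50 | 21 | 13 |
| violet | 4.00 | 24 | 19 |
| violet | 5.00 | 30 | 20 |
| teal | 1.00 | 13 | 9 |
| teal | 2.00 | 25 | 18 |
| teal | 3.00 | 30 | 22 |
| teal | 4.00 | 35 | 28 |
| teal | 5.00 | 39 | 33 |
| amber | 1.00 | 20 | 8 |
| amber | 2.00 | 30 | 18 |
| amber | 3.00 | 36 | 24 |
| amber | 4.00 | 45 | 33 |
| amber | 5.00 | 45 | 33 |

(standard deviation of a reading: 2 percentage points)

- coupling partner is single-handed; left-handed substrate and right-handed substrate are mirror images of each other, charged as a racemate, each of them at the stated concentration
- the numbers in the tables scatter by 2 percentage points (one standard deviation)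
- an excess is the difference of the two amounts in percent of their sum
- an excess is below zero if the other one leads
- the handed part of coupling partner does not stay in what it makes, so the products of the two hands are mirror images too

* which of the two ends with the higher excess of left-handed product over right-handed product in the product ("neither" if they lie within 2 percentage points) (Wednesday's / Monday's / neither)
* excess of left-handed product over right-handed product in the product at the end, Wednesday's
* excess of left-handed product over right-handed product in the product at the end, Monday's

Write f for the fraction of a hand's own charge still left. In the last readings, ln f(left) / ln f(right), the selectivity factor, gives 1.79 for violet, 1.40 for teal and 2.13 for amber. That is a wide spread, so you take the mean, 1.78. Left-handed loss over time and mean partner gives a rate constant of 0.0845 L mol⁻¹ s⁻¹ in teal and 0.0885 L mol⁻¹ s⁻¹ in amber, so the rate follows the partner.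

Now define the exposure as rate constant times mean partner times time. Then you reckon f(left) as exp(-exposure), f(right) as exp(-exposure/s), and the product excess as (f(right) - f(left)) / (2 - f(left) - f(right)). The crossing lies at exposure = s, where the right-handed substrate has also gone through one lifetime.

For Wednesday's, a first guess lets the partner fall to its charge minus both substrates, which gives exposure 1.29. But that reckons fractions 0.275 and 0.483 for Wednesday's, so its partner is better put at 21.4 mM at the end. The second pass gives 1.62, below s, and an excess of 14.6%.

Monday's exposure, the left-handed lifetimes its partner gives in the time, with the partner again let fall by both substrates, is 5.22, above s, so its reckoned excess is 2.45%. The objection is amber's flat last pair of readings. Yet the expected right-handed gain there is 3.2 percentage points, against a scatter of 2.8 points on a difference, so the pair proves no stop. This reckoning therefore puts Wednesday's ahead.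

The forecast says neither, with 13% for Wednesday's and 14% for Monday's, on amber's end, “which suggests the catalyst dies”. It differs from this reckoning on Monday's.

The flask gives Wednesday's, with 14.3% for Wednesday's and 2.56% for Monday's. At 10.0 min, Monday's keeps 0.75% of its left-handed and 5.2% of its right-handed charge, and exposure 5.22 had put these at 0.541% and 5.33%.

    coupling partner + left-handed substrate → left-handed product (k = 0.0880 L mol⁻¹ s⁻¹)
    coupling partner + right-handed substrate → right-handed product (k = 0.0520 L mol⁻¹ s⁻¹)
    left-handed substrate + racemization catalyst ⇌ right-handed substrate + racemization catalyst, rate k3*[racemization catalyst]*[left-handed substrate] forward; the back reaction follows from the equilibrium constant (k = 2.10 L mol⁻¹ s⁻¹)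
    precatalyst → racemization catalyst (k = 2.10 × 10⁻⁴ s⁻¹)
    2 racemization catalyst → spent catalyst (k = 2.80 L mol⁻¹ s⁻¹)

Take Wednesday's recipe with 26 mM of partner, below both substrates together. Two passes give exposure 0.659, then 0.976, and an excess of 19.2%. The computed flask gives 18.6%.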